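4 amounts and one choice are asked of you here, each about complex with two exchanged, and what you see of it at the end is what was made less what has since been lost.

| setting | south-east | south | east | south-west | alpha | zeta | delta | beta |
|---|---|---|---|---|---|---|---|---|
| starting complex | 21 mM | 21 mM | 21 mM | 42 mM | 21 mM | 21 mM | 21 mM | 21 mM |
| incoming ligand | 27.3 mM | 14 mM | 55 mM | 27.3 mM | 27.3 mM | 27.3 mM (fed, over 40.0 min) | 27.3 mM | 27.3 mM |
| remark | run made earlier | run made earlier | run made earlier | run made earlier | everything together in a closed stirred flask, run for 80 min | a stirred flask in which incoming ligand is dosed at a steady rate over 40.0 min without added volume, worked up at 80 min | one stirred flow tank at steady state, fed with the mixture as stated, mean residence time 400 min | one stirred flow tank at steady state, fed with the mixture as stated, mean residence time 80 min |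
| time |  |  |  |  | 80 min | 80 min |  |  |

- south-east (time / min: complex with two exchanged / %, starting complex / %): 6.00: 9, 42; 15.0: 21, 21; 20.0: 23, 19; 30.0: 27, 12; 40.0: 28, 8; 50.0: 27, 12
- south (time / min: complex with two exchanged / %, starting complex / %): 8.00: 4, 55; 12.0: 5, 49; 20.0: 8, 44; 25.0: 7, 45; 40.0: 6, 42; 60.0: 5, 43; 90.0: 2, 43
- east (time / min: complex with two exchanged / %, starting complex / %): 8.00: 40, 10; 12.0: 53, 4; 20.0: 64, 0; 25.0: 68, 2; 40.0: 69, 0; 60.0: 65, 2; 90.0: 46, 0
- south-west (time / min: complex with two exchanged / %, starting complex / %): 8.00: 7, 51; 15.0: 8, 43; 25.0: 8, 45; 50.0: 8, 43; 90.0: 1, 43

(scatter of a reading: 1.5 percentage points)

* the set-up with the highest amount of complex with two exchanged at the outlet or at the end, in percent of the starting complex put in ("none" if the first two lie within 2 percentage points) (alpha / zeta / delta / beta / none)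
* amount of complex with two exchanged at the outlet or at the end, in percent of the starting complex put in, alpha
* amount of complex with two exchanged at the outlet or at the end, in percent of the starting complex put in, zeta
* amount of complex with two exchanged at the outlet or at the end, in percent of the starting complex put in, delta
* amount of complex with two exchanged at the outlet or at the end, in percent of the starting complex put in, beta

- the stated concentrations are those of everything mixed, before any reaction; amounts are the same in each set-up
- what was read earlier has a scatter of 1.5 percentage points, one standard deviation
- candidate steps: complex with one exchanged + incoming ligand -> leaving ligand + complex with two exchanged; complex with two exchanged -> over-reaction product; starting complex + incoming ligand -> leaving ligand + complex with one exchanged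
- the feed brings no volume worth counting
- the earlier runs were made in a closed, stirred flask

Follow the rates. In the south-east run the starting complex goes at first at a fractional rate of 0.145 /min, but between 15.0 min and 30.0 min at 0.0373 /min, slower by a factor of 3.89, as the incoming ligand is consumed; it is the limiting reagent, with 1.30 equivalents against the 2 that both exchanges take.

The step that loses complex with two exchanged takes no ligand, so its fractional rate does not fade with the others. In the east run the reading falls from 69% at 40.0 min to 46% at 90.0 min, which gives k_L = 0.00811 /min, the loss constant, the fraction lost per minute.

So in my reckoning the south-east reading of 28% at 40.0 min decays to 20.2% at 80 min for alpha. Steady dosing over 40.0 min delivers the ligand on average 20.0 min later; taking both exchanges as proportional to ligand, the same amount forms but is younger by that delay, which multiplies it by exp(k_L d) = 1.18. That puts zeta at 23.8%, ahead of alpha by 3.6 percentage points. In a flow tank with mean residence time τ, the share of what was made that leaves unchanged is one over one plus k_L τ, which is 23.6% for delta.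

The forecast gave alpha 18%, zeta 22%, delta 8% and beta 18%, and chose zeta: “The same roughly 37% (product plus over-reaction) forms later, so it has less time to decay”. Its zeta lies below mine.

The flask gives alpha 21.4%, zeta 25.5%, delta 9.41% and beta 20.9%, and the best is zeta.

    complex with one exchanged + incoming ligand → leaving ligand + complex with two exchanged (k = 3.10 /M/min)
    complex with two exchanged → over-reaction product (k = 0.00970 /min)
    starting complex + incoming ligand → leaving ligand + complex with one exchanged (k = 8.20 /M/min)

Zeta stands above alpha by a factor of 1.19, against the 1.18 from k_L. In delta, 1.13 mM of incoming ligand stands in the tank and 21.3% of the starting complex remains, so the ligand balance puts 45.9% of the charge through the second exchange. With k_L as read from the east run, the reckoned share of 23.6% turns that into 10.8%, above the 9.41% that delta gives.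

(The runs were generated by integration for substances that don't exist.)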